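The easy step came first: the pair started level, so an excess could come from a step that takes one hand faster than the other.

| setting | south-west | south-east | delta | theta |
|---|---|---|---|---|
| left-handed substrate | 0.16 M | 0.16 M | 0.16 M | 0.16 M |
| right-handed substrate | 0.16 M | 0.16 M | 0.16 M | 0.16 M |
| solid reagent | 0.31 M | 0.52 M | 0.400 M | 0.250 M |
| remark | run made earlier | run made earlier |  |  |
| time |  |  | 20 h | 20 h |

| run | time / h | right-handed substrate / % | left-handed substrate / % | left-handed product / % |
|---|---|---|---|---|
| south-west | 1.00 | 49.5 | 48.7 | 0 |
| south-west | 2.50 | 48.0 | 48.5 | 0 |
| south-west | 5.00 | 46.6 | 46.5 | 0 |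
| south-west | 8.00 | 44.3 | 44.1 | 0 |
| south-west | 10.0 | 42.4 | 43.2 | 0.1 |
| south-west | 15.0 | 40.3 | 40.3 | 1.0 |
| south-east | 2.50 | 47.5 | 47.1 | 0.9 |
| south-east | 5.00 | 45.4 | 45.7 | 0 |
| south-east | 8.00 | 44.9 | 43.7 | 0.6 |
| south-east | 10.0 | 42.7 | 42.7 | 0.5 |
| south-east | 12.0 | 41.4 | 41.3 | 0.9 |
| south-east | 15.0 | 39.5 | 39.5 | 1.1 |

(standard deviation of a reading: 0.5 percentage points)

1. the flask that ends with the higher excess of right-handed substrate over left-handed substrate among what is left of the two, or "neither" when 2 percentage points or less lies between them (delta / theta / neither)
2. excess of right-handed substrate over left-handed substrate among what is left of the two at the end, delta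
3. excess of right-handed substrate over left-handed substrate among what is left of the two at the end, theta

- coupling partner is single-handed; left-handed substrate and right-handed substrate are mirror images of each other, charged as a racemate, each of them at the stated concentration
- as a solid, counted per litre of solution: solid reagent
- reactions considered so far: coupling partner + right-handed substrate -> right-handed product; left-handed product <-> right-handed product; left-handed substrate <-> achiral form; coupling partner + left-handed substrate -> left-handed product; solid reagent <-> coupling partner; right-handed substrate <-> achiral form
- at the start none of the solid reagent is in solution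
- an excess is the difference of the two amounts in percent of their sum
- an excess is below zero if the other one leads
- the handed part of coupling partner does not stay in what it makes, so the products of the two hands are mirror images too

I read the runs in slow motion. In the first instants, at 1.00 h in the south-west run, right-handed substrate stood at 49.5 %, left-handed substrate at 48.7 % and left-handed product at 0 %. By 8.00 h in the south-west run the hands had fallen together to 44.3 % and 44.1 %, with a reading of 0 % for product. At 15.0 h, averaging both runs, the share missing from the pair read 20.2 %, far more than the 1.05 % of left-handed product, so I took the hand-blind step to the achiral form as the main way out of the pair.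

Right-handed product was not reported, so I counted it as nil. The left hand then trailed by the product, and I took that product over the substrates left, 79.8 %, which gave 1.32 %. Going round again, I ran product and loss on in proportion to 20 h, leaving 73.1 % of substrate. The hand gap, left-handed product over the two substrates left, became 1.92 %. Solid charges of 0.31 M and 0.52 M gave product readings of 1.0 % and 1.1 %, within the scatter, so I expected the same gap in delta and theta, although theta's 0.250 M lies below both runs.

The forecast gave 0 % for delta, 0 % for theta and neither, holding that “no resolution is visible”. Its excesses differed from my gap, but its answer on the two flasks was the one I expected.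

Delta gave 0.656 %, theta 0.656 %, and the comparison came out neither.

    coupling partner + right-handed substrate → right-handed product (k = 1.10 × 10⁻⁶ M⁻¹ s⁻¹)
    left-handed product ⇌ right-handed product (k = 1.70 × 10⁻⁶ s⁻¹)
    left-handed substrate ⇌ achiral form (K = 1.10, k = 5.00 × 10⁻⁶ s⁻¹)
    coupling partner + left-handed substrate → left-handed product (k = 5.50 × 10⁻⁵ M⁻¹ s⁻¹)
    solid reagent ⇌ coupling partner, rate k5*(cs5 - [coupling partner]) while solid is left; crystals form when [coupling partner] > cs5 (solubility = 8.00 mM, k = 2.30 × 10⁻⁵ s⁻¹)
    right-handed substrate ⇌ achiral form (K = 1.10, k = 5.00 × 10⁻⁶ s⁻¹)

At the end of delta, coupling took left-handed substrate at 0.00107 h⁻¹ per unit of it, against 0.0180 h⁻¹ for its forward step to the achiral form. Delta's own amounts put the hand gap, with right-handed product subtracted, at 0.686 %, while my reading-based 1.92 % stood above the result. For a neighbour, theta with 0.42 M of solid reagent, the reckoning again gives 1.92 %, and its own amounts give 0.686 %; the computed excess is 0.656 %.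

(The numbers in the tables were generated by integration for substances that don't exist; noise was put on by code.)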